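**Assumptions:** two-stage one-pot operations (steps 1, 2, 12) count as one step each. Fixed skeleton labels are used throughout: C1 = carbinol carbon bearing iPr; C2, C3 = CH2; C4 = ring-fusion C–Me; C5 = CH2; C6/C7 = oxirane CH / C(Me); C8 = CH2; C9 = ester carbinol; C10 = ring-fusion CH.

## Retrosynthetic overview

1. Target 14 ⇐ epoxy diol 12 + 4-acetoxybenzoyl chloride 13; the oxirane ⇐ C9–OH-directed epoxidation of diol 11.
2. 11 ⇐ β-hydroxy ketone 10 (1,3-anti reduction) ⇐ diene carbinol 8 (diene mono-epoxidation, Pd isomerisation) ⇐ ketone 7 + iPr–M.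
3. 7 ⇐ cyclopropyl ketone 6 (reductive cleavage gives the angular methyl) ⇐ CBS alcohol 4 (directed cyclopropanation) ⇐ trienone 3.
4. 3 ⇐ diazoketone 2 by intramolecular Buchner reaction, which builds the five- and seven-membered rings together from a p-tolyl ring; 2 ⇐ 3-(p-tolyl)propanoic acid 1.
5. Ring order: 5 + 7 together (step 2), transient cyclopropane (step 4, opened in step 6), oxirane (step 11).

## Route

**Step 1**
Reactants: 1, 3-(4-methylphenyl)propanoic acid
Product: 2, 1-diazo-4-(4-methylphenyl)butan-2-one
Conditions: (COCl)2, cat. DMF, CH2Cl2, 0 °C→rt; then CH2N2 (3 equiv), Et2O, 0 °C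
Reagents that add atoms: diazomethane, C=[N+]=[N-]
Why: Acylation of diazomethane by the acid chloride (Arndt–Eistert-type diazoketone synthesis), with excess CH2N2 scavenging HCl; no stereocentre.

**Step 2**
Reactants: 2, 1-diazo-4-(4-methylphenyl)butan-2-one
Product: 3, 6-methyl-3,4-dihydroazulen-1(2H)-one (achiral; C1=O, C10=C4, C9=C8, C7(Me)=C6, C5H2)
Conditions: Rh2(OAc)4 (0.5 mol%), CH2Cl2, reflux, slow addition, acid-free; then Et3N, rt
Reagents that add atoms: none
Why: Intramolecular Buchner reaction: the Rh carbenoid cyclopropanates the ipso/ortho bond (closing the cyclopentanone and norcaradiene rings at once), 6π ring-opening gives the cycloheptatriene, and Et3N moves the ring-fusion H into conjugation; the para methyl ends on C7 with C6=C7 already in its final position.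

**Step 3**
Reactants: 3, 6-methyl-3,4-dihydroazulen-1(2H)-one
Product: 4, (1S)-6-methyl-1,2,3,4-tetrahydroazulen-1-ol
Conditions: (R)-Me-CBS (20 mol%), catecholborane, toluene, −78 °C; basic work-up, used crude
Reagents that add atoms: none
Why: Corey–Bakshi–Shibata reduction; the ketone is flanked by CH2 (small) and a fully substituted alkenyl carbon (large), so the (R)-catalyst gives the (S)-carbinol, a temporary stereocentre used only to relay chirality to C4.

**Step 4**
Reactants: 4, (1S)-6-methyl-1,2,3,4-tetrahydroazulen-1-ol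
Product: 5, (1S,3aR,8aS)-6-methyl-1,2,3,4-tetrahydro-3a,8a-methanoazulen-1-ol (cyclopropane CH2 across C4–C10, cis to OH)
Conditions: Et2Zn (2 equiv), CH2I2 (2 equiv), CH2Cl2, −20→0 °C
Reagents that add atoms: diiodomethane, ICI
Why: Hydroxyl-directed Simmons–Smith (Furukawa) cyclopropanation: the zinc alkoxide delivers CH2 to the allylic tetrasubstituted C10=C4 alkene on the OH face, fixing the absolute configuration of C4.

**Step 5**
Reactants: 5, cyclopropyl carbinol
Product: 6, (3aR,8aS)-6-methyl-3,4-dihydro-3a,8a-methanoazulen-1(2H)-one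
Conditions: Dess–Martin periodinane, NaHCO3, CH2Cl2, 0 °C
Reagents that add atoms: none
Why: Dess–Martin oxidation under buffered, non-acidic conditions; the C1 stereocentre is erased after its relay role and the cyclopropane centres keep the ee.

**Step 6**
Reactants: 6, cyclopropyl ketone
Product: 7, (3aR,8aR)-3a,6-dimethyl-3,3a,4,8a-tetrahydroazulen-1(2H)-one (C4–Me and C10–H trans)
Conditions: SmI2 (2.5 equiv), THF–DMPU, MeOH (2 equiv), −78 °C; pH 7 buffer quench at −78 °C; used at once
Reagents that add atoms: none
Why: SmI2 reductive cleavage of a cyclopropyl ketone: the ketyl breaks the exocyclic C10–CH2 bond (the one overlapping the C=O π system), turning the CH2 into the C4 methyl, and kinetic protonation of the samarium enolate at C10 anti to that axial methyl should give the trans ring fusion.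

**Step 7**
Reactants: 7, trans-fused ketone
Product: 8, (1R,3aR,8aR)-3a,6-dimethyl-1-(propan-2-yl)-1,2,3,3a,4,8a-hexahydroazulen-1-ol
Conditions: i-PrMgCl, anhydrous CeCl3, THF, −78 °C
Reagents that add atoms: isopropylmagnesium chloride, CC(C)[Mg]Cl
Why: Organocerium (Imamoto) 1,2-addition tolerates the very enolisable ketone; attack anti to the C9 substituent on C10 and anti to the angular methyl (α face) gives the β-OH/α-iPr carbinol (C1 R).

**Step 8**
Reactants: 8, diene carbinol
Product: 9, C8–C9 mono-epoxide of 8 (oxirane syn to the C1–OH; C6=C7 untouched)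
Conditions: VO(acac)2 (5 mol%), t-BuOOH (1.2 equiv), CH2Cl2, 0 °C
Reagents that add atoms: tert-butyl hydroperoxide, CC(C)(C)OO
Why: Vanadium-catalysed hydroxyl-directed epoxidation selects the homoallylic C9=C8 alkene over the remote trisubstituted C7=C6; the oxirane configuration is destroyed in step 9.

**Step 9**
Reactants: 9, vinyl epoxide
Product: 10, (3R,3aR,8aR)-3-hydroxy-6,8a-dimethyl-3-(propan-2-yl)-2,3,3a,5,8,8a-hexahydroazulen-4(1H)-one (C9 ketone, C8H2, C6=C7)
Conditions: Pd(PPh3)4 (5 mol%), CH2Cl2, 0 °C→rt
Reagents that add atoms: none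
Why: Pd(0)-catalysed isomerisation of a 1,3-diene mono-epoxide (Suzuki–Oda–Noyori): ionisation at allylic C8 and a 1,2-hydride shift from C9 give the β,γ-unsaturated ketone under neutral conditions, so C6=C7 stays out of conjugation.

**Step 10**
Reactants: 10, β-hydroxy ketone
Product: 11, (3R,3aS,4S,8aR)-6,8a-dimethyl-3-(propan-2-yl)-1,2,3,3a,4,5,8,8a-octahydroazulene-3,4-diol
Conditions: Me4NBH(OAc)3, MeCN–AcOH, −30 °C
Reagents that add atoms: none
Why: Evans–Saksena directed reduction: hydride is delivered intramolecularly from the C1–O-bound borohydride, giving the 1,3-anti diol (C9 S, OH on the face opposite the C1–OH); the reagent does not reduce the ketone without direction.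

**Step 11**
Reactants: 11, diol
Product: 12, 8α,9α-epoxy diol (daucane numbering; C6–C7 oxirane cis to the C9–OH)
Conditions: VO(acac)2 (5 mol%), t-BuOOH (1.5 equiv), CH2Cl2, 0 °C→rt
Reagents that add atoms: tert-butyl hydroperoxide, CC(C)(C)OO
Why: Vanadium-catalysed directed epoxidation by the homoallylic secondary C9–OH delivers oxygen to the same (α) face, which is also the face away from the angular methyl, setting both oxirane carbons.

**Step 12**
Reactants: 12, epoxy diol; 13, 4-acetoxybenzoyl chloride
Product: 14, target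
Conditions: DMAP, pyridine, CH2Cl2, 0→40 °C; then NH4OAc, MeOH–H2O, rt
Reagents that add atoms: none (13 is a reactant; its acetyl group is removed in the second stage)
Why: DMAP-catalysed acylation takes only the secondary C9–OH (the tertiary C1–OH is inert), and the phenolic acetate is then cleaved by mild ammonolysis much faster than the alkyl benzoate, without touching the epoxide; no stereocentre changes.

## Compound list

1 | 3-(4-methylphenyl)propanoic acid | Cc1ccc(CCC(=O)O)cc1 | starting material
2 | 1-diazo-4-(4-methylphenyl)butan-2-one | Cc1ccc(CCC(=O)C=[N+]=[N-])cc1 | intermediate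
3 | 6-methyl-3,4-dihydroazulen-1(2H)-one | O=C1CCC2=C1C=CC(C)=CC2 | intermediate
4 | (1S)-6-methyl-1,2,3,4-tetrahydroazulen-1-ol | O[C@H]1CCC2=C1C=CC(C)=CC2 | intermediate
5 | (1S,3aR,8aS)-6-methyl-1,2,3,4-tetrahydro-3a,8a-methanoazulen-1-ol | O[C@H]1CC[C@]23CC=C(C)C=C[C@]12C3 | intermediate
6 | (3aR,8aS)-6-methyl-3,4-dihydro-3a,8a-methanoazulen-1(2H)-one | O=C1CC[C@]23CC=C(C)C=C[C@]12C3 | intermediate
7 | (3aR,8aR)-3a,6-dimethyl-3,3a,4,8a-tetrahydroazulen-1(2H)-one | O=C1CC[C@]2(C)CC=C(C)C=C[C@H]21 | intermediate
8 | (1R,3aR,8aR)-3a,6-dimethyl-1-(propan-2-yl)-1,2,3,3a,4,8a-hexahydroazulen-1-ol | CC(C)[C@]1(O)CC[C@]2(C)CC=C(C)C=C[C@H]21 | intermediate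
9 | C8–C9 epoxide of 8, oxirane syn to C1–OH | CC(C)[C@]1(O)CC[C@]2(C)CC=C(C)[C@H]3O[C@H]3[C@H]21 | intermediate
10 | (3R,3aR,8aR)-3-hydroxy-6,8a-dimethyl-3-(propan-2-yl)-2,3,3a,5,8,8a-hexahydroazulen-4(1H)-one | CC(C)[C@]1(O)CC[C@]2(C)CC=C(C)CC(=O)[C@H]21 | intermediate
11 | (3R,3aS,4S,8aR)-6,8a-dimethyl-3-(propan-2-yl)-1,2,3,3a,4,5,8,8a-octahydroazulene-3,4-diol | CC(C)[C@]1(O)CC[C@]2(C)CC=C(C)C[C@H](O)[C@H]21 | intermediate
12 | 8α,9α-epoxy diol | CC(C)[C@]1(O)CC[C@]2(C)C[C@@H]3O[C@]3(C)C[C@H](O)[C@H]21 | intermediate
13 | 4-acetoxybenzoyl chloride | CC(=O)Oc1ccc(cc1)C(Cl)=O | starting material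
14 | target | CC(C)[C@]1(O)CC[C@]2(C)C[C@@H]3O[C@]3(C)C[C@H](OC(=O)c3ccc(O)cc3)[C@H]21 | target

## Step count and risks

Total steps: 12. Longest linear sequence: 12 (from 1).

Steps most likely to fail:

- **Step 4.** Alcohol 4 is a trienyl carbinol that ionises easily, and the carbenoid must choose one of three alkenes. Fallback: drop the carbinol/cyclopropane relay (steps 3–6) and make racemic 7 directly by copper-mediated conjugate methylation of enone 3 (MeMgBr, CuBr·SMe2, TMSCl), then obtain the single enantiomer by lipase-catalysed kinetic resolution (acylation of the C9–OH) at diol 11.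
- **Step 6.** Three things can go wrong: cleavage of the ring-fusion bond instead of the exocyclic one, the C10 epimer from protonation, and isomerisation of the sensitive dienyl ketone 7. Fallback: reverse the order. Add i-PrMgCl/CeCl3 to cyclopropyl ketone 6, which has no acidic C10–H; attack anti to the cyclopropane CH2 gives the same C1 configuration. Then open the dienyl cyclopropane with Li/NH3 (dissolving-metal vinylcyclopropane cleavage). The resulting diene would be carried on as in steps 8–10 or, if the 1,4-diene forms, by hydroboration of the C9=C10 alkene; the face selectivity of that hydroboration would need to be checked.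
- **Step 9.** The π-allyl palladium intermediate could be trapped by the C1–OH (cyclic ether) or eliminate to a dienol. Fallback: open vinyl epoxide 9 with LiAlH4 at allylic C8 to give the 9-epi diol, then oxidise the secondary alcohol selectively (Dess–Martin) to reach the same ketone 10; this costs one extra step.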